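## Structural features

The target is a flavanone, a chroman-4-one in which ring A (a benzene ring) is fused through C4a and C8a to ring C, a six-membered dihydropyranone made of O1, C2, C3 and the C4 carbonyl carbon; ring B, a 3,4-dimethoxyphenyl group, is joined to C2 by a single bond. Ring A carries three adjacent methoxy groups on C5, C6 and C7 and a hydrogen on C8, so C4a is flanked on both sides by oxygen-bearing carbons (C5 and C8a) and the C5 methoxy group lies peri to the carbonyl. There is one stereocentre, C2 (S); it has no stereogenic neighbour, so nothing in the molecule can relay its configuration and it must be set by a chiral reagent or catalyst. C2 is benzylic, carries the ring oxygen and sits β to the ketone, which makes it the fragile point: enolisation towards C3 lets O1 leave from C2 (retro-oxa-Michael ring opening), and reclosure returns racemic material. Base, heat and strong acid therefore have to be avoided once C2 is set, whereas the five aryl methyl ethers are robust, with only the C5 ether at some risk from strong Lewis acids that chelate to the C4 carbonyl. The carbon skeleton is not the real difficulty; the difficulty is to create a configurationally labile C2 late, under near-neutral conditions and with high face selectivity. The key step exploits the fact that C4 is one isolated carbonyl carbon between C4a of ring A and C3, with O1 attached to C8a ortho to C4a. An ortho-iodophenol therefore supplies ring A with O1, carbon monoxide supplies C4, and a terminal arylalkyne supplies C3, C2 and ring B; the flat flavone that results is the prochiral substrate for C2.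

## Logic of the disconnections

**10 to 8 (through 9).** The C2–H and C3–H bonds are cut, that is, the two hydrogens across C2–C3 are removed. This takes away the only stereocentre and turns ring C into a fully conjugated pyranone that cannot racemise or ring-open, so no stereochemical information has to survive the skeleton-building step. The demand on the forward step is threefold. Hydride must reach the Re face of C2 under catalyst control. Only C2=C3 may be reduced, not C4=O or the arenes. The enolate that results must be masked at once (as 9) so that it cannot expel O1.

**8 to 3, 4 and 5 (through 7 and 6).** Three bonds of ring C are cut: C4a–C4, C3–C4 and O1–C2. The mapping is exact: the iodine-bearing carbon of 3 is C4a, its hydroxyl-bearing carbon is C8a and its methoxy-bearing carbons are C5, C6 and C7. The terminal alkyne carbon of 4 is C3 and the internal one is C2, and 5 is C4. The cut is made here because C4 is a one-carbon carbonyl linchpin and because every oxygen substituent of both aromatic rings is then present from the start. The gain is a fall from a bicyclic, penta-oxygenated heterocycle to two monocyclic arenes and a gas, joined convergently. The forward step must take up 5 faster than it couples 3 directly with 4, at a C–I bond that is hindered and electron-rich. It must also close ring C in the 6-endo sense from 6, which the relay through 7 secures. The hydroxyl group of 3 is left free because it is the nucleophile of the ring closure.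

**3 to 1 and 2.** The C4a–I bond is cut. The hydroxyl group of 1 directs an electrophile ortho, the two ortho positions are equivalent by symmetry and are the only unsubstituted ring positions, so only one mono-iodide can form. The gain is a cheap, symmetrical commercial phenol. The forward step must stop after one iodination and must not oxidise the very electron-rich ring.

## Other disconnections considered

**Alternative 1:** Ring A is cut at C4a–C8a and C5–C6 (with C8–C8a formally broken and remade), so that it is built from open chains. In the forward sense 2,3-dimethoxycyclobut-2-en-1-one A1 would be heated with the chiral methyl ynol ether A2, (3S,5R)-5-(3,4-dimethoxyphenyl)-1-methoxy-5-(triethylsilyloxy)-3-(triisopropylsilyloxy)pent-1-yne. A1 opens in a 4π electrocyclic step and adds across the triple bond of A2 in a [2+2] sense; a second 4π opening, a 6π electrocyclisation and tautomerisation would give the phenol A3, 2-[(1S,3R)-3-(3,4-dimethoxyphenyl)-3-(triethylsilyloxy)-1-(triisopropylsilyloxy)propyl]-3,4,5-trimethoxyphenol. Selective removal of the triethylsilyl group, Mitsunobu closure of O1–C2 with inversion (3R becoming 2S), removal of the triisopropylsilyl group and oxidation at C4 would lead to 10.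
- In its favour: the substitution pattern of ring A is fixed by the mechanism, no metal or toxic gas is needed, and C2 is set on an open chain without passing through a flat intermediate.
- Against it here: ring A is already available as 1, so building it is wasted effort. A2 needs two stereocentres, one of which (C4) is later destroyed, and two different silyl groups. Mitsunobu displacement at a carbinol activated by a 3,4-dimethoxyphenyl group risks ionisation and loss of configuration.
- Comparison: on regiocontrol of ring A the two plans are equal (mechanism there, symmetry of 1 here). The alternative is better in avoiding carbon monoxide under pressure and in not resting on one late enantioselective reduction. It is far worse in step economy (well over ten steps against three) and in convergence.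

**Alternative 2:** The O1–C8a bond is cut. The anti bromo diol A4, (1S,3S)-1-(6-bromo-2,3,4-trimethoxyphenyl)-3-(3,4-dimethoxyphenyl)propane-1,3-diol, would be cyclised with Pd(OAc)2, a bulky biarylphosphine and Cs2CO3. This would give the 2,4-cis flavan-4-ol A5, (2S,4S)-2-(3,4-dimethoxyphenyl)-5,6,7-trimethoxychroman-4-ol, which a mild oxidation at C4 would convert into 10.
- In its favour: only the C2 hydroxyl can reach C8a through a six-membered ring (the C4 hydroxyl would have to form a four-membered ring), so no protecting group is needed. The C2–O bond is not broken in the coupling, so configuration is retained. Both stereocentres would come from well-understood carbonyl reductions, and the enantiomeric purity of A4 could be raised by crystallisation before ring closure.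
- Against it here: secondary benzylic alkoxides on palladium are prone to β-hydride elimination, which would oxidise a carbinol and reduce the C–Br bond. The C4 stereocentre is made only to be oxidised away. A4 itself needs about four steps, for about six in all.
- Comparison: both plans close ring C with palladium, so on the metal they are equal. The alternative is better in stereochemical security, since C2 is never part of a flat or enolisable system before the last step. The chosen plan is better in bond economy (three skeletal bonds in one step against one), in redox economy and in length.

**Alternative 3:** C3–C4 and O1–C2 are cut in a formal [4+2] sense. 2-(Hydroxymethyl)-3,4,5-trimethoxyphenol A6, reachable from 1 by ortho-hydroxymethylation, would lose water under a chiral BINOL-derived phosphoric acid to give the ortho-quinone methide A7, 3,4,5-trimethoxy-6-methylidenecyclohexa-2,4-dien-1-one. A7, bound to the catalyst, would add 3,4-dimethoxystyrene A8 to give the flavan A9, (2S)-2-(3,4-dimethoxyphenyl)-5,6,7-trimethoxychromane; benzylic oxidation at C4 would then be needed to reach 10.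
- In its favour: ring C and the C2 stereocentre are made in one operation from two simple components, without metal or carbon monoxide, and C2 of A9 cannot epimerise because there is no carbonyl group.
- Against it here: A9 lacks the C4 oxygen, and installing it late means oxidising a CH2 group next to a C2–H bond that is both benzylic and α to oxygen. Loss of that hydrogen by over-oxidation would erase the stereocentre. A8 has no hydrogen-bonding group to hold it to the catalyst, so enantiocontrol would rest on steric contacts alone. A7 is unsubstituted at the methide carbon and prone to self-condensation, and A8 to acid-induced oligomerisation.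
- Comparison: the step count (three to four) is equal to that of the chosen plan, and setting C2 during ring formation is arguably the better, more direct use of a catalyst. The chosen plan is better in that carbon monoxide delivers C4 at the correct oxidation level, so no late oxidation is needed.

Key step: step 2

Assumption: the (S) enantiomer of DTBM-SEGPHOS is taken to direct the copper hydride to the Re face of C2 of 8, which gives (2S). If a trial on unsubstituted flavone were to show the opposite sense, the (R) ligand would be used and nothing else in the route would change.

## Route

**Step 1**
Reactants: 1 3,4,5-trimethoxyphenol; 2 N-iodosuccinimide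
Product: 3 2-iodo-3,4,5-trimethoxyphenol
Conditions: NIS (1.0 equiv), MeCN, −20 °C to 0 °C, dark; aq. Na2S2O3 work-up
Reagents that add atoms: N-iodosuccinimide, O=C1CCC(=O)N1I
Why: Electrophilic aromatic iodination of a strongly activated phenol; the hydroxyl group directs ortho, and the two ortho positions are equivalent by symmetry and are the only free ring positions, so a single mono-iodide can form. One equivalent of reagent at low temperature without added acid should limit a second iodination and oxidation of the ring.

**Step 2**
Reactants: 3 2-iodo-3,4,5-trimethoxyphenol; 4 4-ethynyl-1,2-dimethoxybenzene; 5 carbon monoxide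
Product: 8 5,6,7,3',4'-pentamethoxyflavone [2-(3,4-dimethoxyphenyl)-5,6,7-trimethoxy-4H-chromen-4-one], via ynone 6 (not isolated), via enaminone 7 (not isolated)
Conditions: PdCl2(PPh3)2 (5 mol %), CO (20 bar), 4 (1.3 equiv), Et2NH (solvent), 120 °C, autoclave
Reagents that add atoms: carbon monoxide, [C-]#[O+]
Why: This is the palladium-catalysed carbonylative Sonogashira-type annulation of ortho-iodophenols with terminal alkynes, a known flavone synthesis. Zerovalent palladium, formed from PdCl2(PPh3)2 in the amine, inserts into the C4a–I bond of 3, and carbon monoxide inserts to give the aroyl complex of divalent palladium. CO uptake should win over direct alkynylation because the aryl–palladium carbon is flanked by the C5 methoxy and C8a hydroxyl groups, the electron-rich aryl group migrates readily to CO, and the CO pressure and the absence of copper salts push the same way. Diethylamine deprotonates the palladium-bound alkyne 4, and reductive elimination forms C3–C4 and releases ynone 6. Diethylamine then adds to the β-carbon of 6 to give enaminone 7, and the C8a hydroxyl attacks the same carbon (C2) and expels the amine, so ring C closes by a 6-endo-trig addition–elimination that forms O1–C2. Because the amine has occupied C2 and made C3 a nucleophilic enamine carbon, the 5-exo attack at C3 that would lead to an aurone has no electrophilic site left. No stereocentre is formed; 8 is flat, and the aromatic character of its pyranone ring makes the closure irreversible. The free phenol needs no protection because it is the nucleophile of the final event.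

**Step 3**
Reactants: 8 5,6,7,3',4'-pentamethoxyflavone
Product: 10 (2S)-5,6,7,3',4'-pentamethoxyflavanone [(2S)-2-(3,4-dimethoxyphenyl)-5,6,7-trimethoxy-2,3-dihydro-4H-chromen-4-one], via silyl enol ether 9 (not isolated)
Conditions: Cu(OAc)2 (5 mol %), (S)-DTBM-SEGPHOS (5.5 mol %), (EtO)2MeSiH (3 equiv), toluene, 0 °C to rt; then 1 M HCl, THF, 0 °C
Reagents that add atoms: none
Why: Asymmetric copper hydride conjugate reduction (1,4-hydrosilylation) of a 2-substituted chromone: the ligated monovalent copper hydride formed from Cu(OAc)2 and the silane adds across C2=C3, the chiral bisphosphine pocket directing hydride to the Re face of C2 to set (2S), and silyl transfer to the copper enolate gives 9 and regenerates the hydride. Trapping as 9 protects C4 from 1,2-reduction and keeps the enolate from expelling O1, and the cold acidic hydrolysis protonates C3 (not a stereocentre) without touching C2.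

## Compound list

1 | 3,4,5-trimethoxyphenol | COc1cc(O)cc(OC)c1OC | starting material
2 | N-iodosuccinimide | O=C1CCC(=O)N1I | starting material
3 | 2-iodo-3,4,5-trimethoxyphenol | COc1cc(O)c(I)c(OC)c1OC | intermediate
4 | 4-ethynyl-1,2-dimethoxybenzene | C#Cc1ccc(OC)c(OC)c1 | starting material
5 | carbon monoxide | [C-]#[O+] | starting material
6 | 3-(3,4-dimethoxyphenyl)-1-(6-hydroxy-2,3,4-trimethoxyphenyl)prop-2-yn-1-one (ynone; not isolated) | COc1ccc(C#CC(=O)c2c(O)cc(OC)c(OC)c2OC)cc1OC | intermediate
7 | (E)-3-(diethylamino)-3-(3,4-dimethoxyphenyl)-1-(6-hydroxy-2,3,4-trimethoxyphenyl)prop-2-en-1-one (enaminone; not isolated; drawn as the expected E isomer, the geometry being lost on ring closure) | CCN(CC)/C(=C/C(=O)c1c(O)cc(OC)c(OC)c1OC)c1ccc(OC)c(OC)c1 | intermediate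
8 | 5,6,7,3',4'-pentamethoxyflavone [2-(3,4-dimethoxyphenyl)-5,6,7-trimethoxy-4H-chromen-4-one] | COc1ccc(-c2cc(=O)c3c(cc(OC)c(OC)c3OC)o2)cc1OC | intermediate
9 | (2S)-4-{[diethoxy(methyl)silyl]oxy}-2-(3,4-dimethoxyphenyl)-5,6,7-trimethoxy-2H-chromene (silyl enol ether; not isolated) | COc1ccc([C@@H]2C=C(O[Si](C)(OCC)OCC)c3c(cc(OC)c(OC)c3OC)O2)cc1OC | intermediate
10 | (2S)-5,6,7,3',4'-pentamethoxyflavanone [(2S)-2-(3,4-dimethoxyphenyl)-5,6,7-trimethoxy-2,3-dihydro-4H-chromen-4-one] | COc1ccc([C@@H]2CC(=O)c3c(cc(OC)c(OC)c3OC)O2)cc1OC | target

## Step count and least certain steps

Total step count: 3. Longest linear sequence: 3 steps (1 to 3 to 8 to 10); 4 and 5 enter at step 2.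

**Step 3 (enantioselective reduction), the least certain.**
- Hydride delivery may be slow or poorly face-selective, because C2=C3 of 8 is a vinylogous ester deactivated further by five donor groups and C2 is fully substituted.
- 1,2-Reduction at C4 may compete.
- The C8a aryloxide may undergo β-elimination from the copper enolate before silyl transfer, which would open ring C and lose the configuration.
- Racemisation by the same ring opening may occur if the hydrolysis of 9 is allowed to become basic.

Fallback (hydrogenation and reoxidation instead of conjugate hydride addition, with no enolate at any stage): setting out from 8, asymmetric hydrogenation would be run with the chiral carbene–ruthenium catalyst generated from Ru(cod)(2-methylallyl)2, enantiopure 1,3-bis[1-(naphthalen-1-yl)ethyl]-4,5-dihydroimidazolium tetrafluoroborate and KOtBu, under H2 pressure in hexane/toluene. The hand of the carbene ligand would be chosen for the 2S series. All hydrogens should be delivered from one face to C2=C3 and C4=O, giving the cis flavan-4-ol (2S,4S)-2-(3,4-dimethoxyphenyl)-5,6,7-trimethoxychroman-4-ol F1 (the same structure as A5). Oxidation of the C4 carbinol with Dess–Martin periodinane in CH2Cl2 at 0 °C to rt, which does not involve C2, would rejoin the route at 10.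

**Step 2 (key step).**
- The aryl–palladium intermediate may couple with the alkyne before CO uptake, followed by closure of a five-membered ring onto the triple bond.
- Diethylamine may capture the aroyl–palladium intermediate (aminocarbonylation).
- Oxidative addition at the hindered, electron-rich C–I bond may be slow, with reductive loss of iodine.
- 6 may close in the 5-exo sense if amine addition lags.

Fallback (classical chalcone route, no palladium or carbon monoxide): setting out from 1, C-acetylation ortho to the hydroxyl group with AcOH and BF3·OEt2 at about 90 °C (Friedel–Crafts acylation) would give 1-(6-hydroxy-2,3,4-trimethoxyphenyl)ethan-1-one F2. Claisen–Schmidt condensation of F2 with commercial 3,4-dimethoxybenzaldehyde (KOH, EtOH, rt) would give the chalcone (E)-3-(3,4-dimethoxyphenyl)-1-(6-hydroxy-2,3,4-trimethoxyphenyl)prop-2-en-1-one F3. Oxidative cyclisation with catalytic I2 in DMSO at about 130 °C (oxa-Michael closure, then dehydrogenation with DMSO as terminal oxidant) would rejoin the route at 8.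

**Step 1.**
- A second iodination may occur at the remaining ortho position.
- The iodonium source may oxidise the very electron-rich phenol.
- Iodine may be lost by protodeiodination in acid or light.

Fallback (directed ortho-metalation instead of electrophilic substitution, which introduces exactly one iodine): setting out from 1, the phenol would be protected with chloromethyl methyl ether and iPr2NEt in CH2Cl2 as 1,2,3-trimethoxy-5-(methoxymethoxy)benzene F4. Lithiation with n-butyllithium in THF at 0 °C at the position between the acetal oxygen and the neighbouring methoxy group, followed by I2, would give 2-iodo-3,4,5-trimethoxy-1-(methoxymethoxy)benzene F5. Cleavage of the acetal with HCl in MeOH at rt would rejoin the route at 3.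

## Further compounds

F1 | step 3 | (2S,4S)-2-(3,4-dimethoxyphenyl)-5,6,7-trimethoxychroman-4-ol | COc1ccc([C@@H]2C[C@H](O)c3c(cc(OC)c(OC)c3OC)O2)cc1OC
F2 | step 2 | 1-(6-hydroxy-2,3,4-trimethoxyphenyl)ethan-1-one | CC(=O)c1c(O)cc(OC)c(OC)c1OC
F3 | step 2 | (E)-3-(3,4-dimethoxyphenyl)-1-(6-hydroxy-2,3,4-trimethoxyphenyl)prop-2-en-1-one | COc1ccc(/C=C/C(=O)c2c(O)cc(OC)c(OC)c2OC)cc1OC
F4 | step 1 | 1,2,3-trimethoxy-5-(methoxymethoxy)benzene | COCOc1cc(OC)c(OC)c(OC)c1
F5 | step 1 | 2-iodo-3,4,5-trimethoxy-1-(methoxymethoxy)benzene | COCOc1cc(OC)c(OC)c(OC)c1I
A1 | alternative 1 | 2,3-dimethoxycyclobut-2-en-1-one | COC1=C(OC)C(=O)C1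
A2 | alternative 1 | (3S,5R)-5-(3,4-dimethoxyphenyl)-1-methoxy-5-(triethylsilyloxy)-3-(triisopropylsilyloxy)pent-1-yne | COC#C[C@@H](O[Si](C(C)C)(C(C)C)C(C)C)C[C@@H](O[Si](CC)(CC)CC)c1ccc(OC)c(OC)c1
A3 | alternative 1 | 2-[(1S,3R)-3-(3,4-dimethoxyphenyl)-3-(triethylsilyloxy)-1-(triisopropylsilyloxy)propyl]-3,4,5-trimethoxyphenol | COc1c(OC)c(OC)cc(O)c1[C@@H](O[Si](C(C)C)(C(C)C)C(C)C)C[C@@H](O[Si](CC)(CC)CC)c1ccc(OC)c(OC)c1
A4 | alternative 2 | (1S,3S)-1-(6-bromo-2,3,4-trimethoxyphenyl)-3-(3,4-dimethoxyphenyl)propane-1,3-diol | COc1ccc([C@@H](O)C[C@H](O)c2c(Br)cc(OC)c(OC)c2OC)cc1OC
A5 | alternative 2 | (2S,4S)-2-(3,4-dimethoxyphenyl)-5,6,7-trimethoxychroman-4-ol | COc1ccc([C@@H]2C[C@H](O)c3c(cc(OC)c(OC)c3OC)O2)cc1OC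
A6 | alternative 3 | 2-(hydroxymethyl)-3,4,5-trimethoxyphenol | COc1cc(O)c(CO)c(OC)c1OC
A7 | alternative 3 | 3,4,5-trimethoxy-6-methylidenecyclohexa-2,4-dien-1-one | C=C1C(=O)C=C(OC)C(OC)=C1OC
A8 | alternative 3 | 3,4-dimethoxystyrene (4-ethenyl-1,2-dimethoxybenzene) | C=Cc1ccc(OC)c(OC)c1
A9 | alternative 3 | (2S)-2-(3,4-dimethoxyphenyl)-5,6,7-trimethoxychromane | COc1ccc([C@@H]2CCc3c(cc(OC)c(OC)c3OC)O2)cc1OC
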